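**Plan**

1. Target numbering: bicyclo[3.2.1]octane with C1 (prenyl bridgehead), C2–C3–C4 (acylated, enolized 1,3-dione bridge), C5 (methyl bridgehead), C6 (CH–CMe2OH), C7 (CH2), C8 (bridging C=O).
2. Cuts, in retrosynthetic order: C6–C7 together with the carbinol C–O bond; C1–prenyl; C5–alkenyl; C1–C7; aryl–acyl.
3. Enabling feature: C6 and C7 are both β to the C8 ketone (like polarity) and stand 1,3-diaxial on the six-membered ring C1–C2–C3–C4–C5–C8, and C6 carries the carbinol carbon. A primary C7 radical on C1 can therefore close 5-exo onto a 2-methylprop-1-enyl group on C5, and the tertiary radical left on the carbinol carbon takes up O2.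
4. Forward: Friedel–Crafts acylphloroglucinol; C7 attached as CH2SePh; two dearomatizing C-alkylations (alkenyl at C5, prenyl at C1) give the fully substituted six-membered ring; the five-membered ring C1–C8–C5–C6–C7 closes last and completes the bicycle.
5. Stereochemistry: the side-chain centre is bought as (R)-2-methylbutanoic acid; C5 is set by Pd/chiral bisphosphine catalysis; C1 by a ligand-controlled Tsuji–Trost prenylation; C6 is relayed from C1/C5 in the ring closure (exo).

Key step: step 6

Remark on the chemistry: the enolized β-triketone units are drawn as one tautomer throughout (the tautomers equilibrate freely), and the CIP descriptors refer to the tautomer drawn.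

**Route**

Step 1
Reactants: 1 (2R)-2-methylbutanoic acid
Product: 2 (2R)-2-methylbutanoyl chloride
Conditions: (COCl)2, DMF (cat.), CH2Cl2, 0 °C to rt
Reagents that add atoms: oxalyl chloride, O=C(Cl)C(=O)Cl
Why: Acid chloride formation through the chloroiminium salt from DMF and oxalyl chloride, run cold and without base so that the α-stereocentre is not enolized.

Step 2
Reactants: 2 (2R)-2-methylbutanoyl chloride; 3 2-methylbenzene-1,3,5-triol
Product: 4 (2R)-2-methyl-1-(2,4,6-trihydroxy-3-methylphenyl)butan-1-one
Conditions: AlCl3 (3.5 equiv), CH2Cl2/PhNO2, 0 °C to rt; aq. HCl work-up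
Reagents that add atoms: none
Why: Friedel–Crafts acylation of the electron-rich triol; the two free ring positions are equivalent, the first acyl group deactivates the ring against a second one, and the low temperature should spare the α-stereocentre.

Step 3
Reactants: 4 (2R)-2-methyl-1-(2,4,6-trihydroxy-3-methylphenyl)butan-1-one
Product: 6 (2R)-2-methyl-1-{2,4,6-trihydroxy-3-methyl-5-[(phenylselanyl)methyl]phenyl}butan-1-one, via ortho-quinone methide 5 (not isolated)
Conditions: PhSeH (1.5 equiv), 37% aq. CH2O, NaOAc (cat.), EtOH, rt, argon
Reagents that add atoms: formaldehyde, C=O; benzeneselenol, [SeH]c1ccccc1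
Why: Mannich-type three-component (phenylselanyl)methylation, the selenium counterpart of the thiol/formaldehyde alkylthiomethylation of phenols and cyclic 1,3-diones: formaldehyde attacks the only unsubstituted ring carbon, loss of water gives ortho-quinone methide 5, and the soft selenol adds to its methylene carbon (hetero-Michael addition), the excess of selenol outcompeting attack by a second arene.

Step 4
Reactants: 6 (2R)-2-methyl-1-{2,4,6-trihydroxy-3-methyl-5-[(phenylselanyl)methyl]phenyl}butan-1-one
Product: 7 (6R)-3,5-dihydroxy-6-methyl-4-[(2R)-2-methylbutanoyl]-6-(2-methylprop-1-en-1-yl)-2-[(phenylselanyl)methyl]cyclohexa-2,4-dien-1-one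
Conditions: 1-bromo-2-methylprop-1-ene, Pd2(dba)3 (2.5 mol%), DTBM-SEGPHOS (6 mol%, the enantiomer that furnishes the (6R) product), K3PO4, toluene, 60 °C, argon (sealed vessel)
Reagents that add atoms: 1-bromo-2-methylprop-1-ene, CC(C)=CBr
Why: Proposed new method: Pd-catalysed enantioselective dearomative C-alkenylation of a phenol with an alkenyl bromide; oxidative addition of the bromide to zerovalent palladium, exchange of bromide for the phenoxide of 6, O-to-C shift to a C-bound palladium dienone at the methyl-bearing ring carbon and C(sp3)–C(sp2) reductive elimination should create the quaternary centre, the chiral bisphosphine choosing the enantioface; the closest known reaction types are the Pd-catalysed asymmetric α-alkenylation of ketone enolates to α-quaternary ketones and the Pd-catalysed arylative dearomatization of naphthols; the methyl-bearing carbon should react because the selanylmethyl-bearing one is more hindered and the acyl-bearing one is the unreactive centre of a β-triketone; the alkene has to be installed as such because, by analogy with the 2,4,4-trimethylpentenes, a 2-methylprop-1-enyl group on a quaternary carbon is expected to be less stable than its 2-methylallyl isomer and so is not reached cleanly by isomerization.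

Step 5
Reactants: 7 (6R)-3,5-dihydroxy-6-methyl-4-[(2R)-2-methylbutanoyl]-6-(2-methylprop-1-en-1-yl)-2-[(phenylselanyl)methyl]cyclohexa-2,4-dien-1-one
Product: 8 (2R,6R)-5-hydroxy-6-methyl-4-[(2R)-2-methylbutanoyl]-2-(3-methylbut-2-en-1-yl)-6-(2-methylprop-1-en-1-yl)-2-[(phenylselanyl)methyl]cyclohex-4-ene-1,3-dione
Conditions: 3-methylbut-2-en-1-yl acetate, [Pd(C3H5)Cl]2 (2.5 mol%), (R,R)-DACH-phenyl ligand {N,N'-[(1R,2R)-cyclohexane-1,2-diyl]bis[2-(diphenylphosphanyl)benzamide]} (7.5 mol%), Et3N, CH2Cl2, 0 °C to rt, argon
Reagents that add atoms: 3-methylbut-2-en-1-yl acetate, CC(C)=CCOC(C)=O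
Why: Tsuji–Trost asymmetric allylic alkylation of a 2-substituted cyclic 1,3-dicarbonyl enol: the selanylmethyl-bearing carbon is the only ring carbon left that can be quaternized, attack at the unsubstituted allyl terminus gives the linear prenyl group, and the ligand-defined pocket (antipodal ligand if needed) selects the enol face so that prenyl enters anti to the alkenyl group, which places CH2SePh cis to it (2R).

Step 6
Reactants: 8 (2R,6R)-5-hydroxy-6-methyl-4-[(2R)-2-methylbutanoyl]-2-(3-methylbut-2-en-1-yl)-6-(2-methylprop-1-en-1-yl)-2-[(phenylselanyl)methyl]cyclohex-4-ene-1,3-dione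
Product: 10 (1R,5R,6R)-4-hydroxy-6-(2-hydroxypropan-2-yl)-5-methyl-3-[(2R)-2-methylbutanoyl]-1-(3-methylbut-2-en-1-yl)bicyclo[3.2.1]oct-3-ene-2,8-dione, via tertiary hydroperoxide 9 (not isolated)
Conditions: Bu3SnH (2.5 equiv, syringe pump), AIBN (cat.), dry air (slow stream), toluene (0.01 M), 70 °C; then PPh3, rt
Reagents that add atoms: dioxygen, O=O
Why: Bu3Sn• abstracts the phenylselanyl group to leave the primary C7 radical (a β-keto, homoenolate-type radical, i.e. C7 with reversed polarity), which adds to the CH carbon of the 2-methylprop-1-enyl group on C5 to form C6–C7; the tertiary radical so formed is captured by O2, the peroxyl radical takes hydrogen from Bu3SnH to carry the chain, and PPh3 reduces hydroperoxide 9 to the carbinol. The closest known reaction type is the tin hydride/O2 radical cyclization–hydroxylation of alkyl halides and selenides. The ring closed is the cyclopentanone ring C1–C8–C5–C6–C7, by 5-exo-trig attack across the 1,3-diaxial positions of the existing six-membered ring, which turns the monocycle into the bicyclo[3.2.1]octane. The only new stereocentre, C6, is set by the transition state in which the CMe2 terminus points away from the C2–C3–C4 bridge (exo, toward C8) and the small vinylic hydrogen lies over the ring; C1 and C5 are already fixed and only their cis arrangement allows closure. The step needs ring closure to beat capture of the primary radical by O2 or Bu3SnH and the competing 1,2-acyl shift, and it needs the tertiary radical to meet O2 before it adds to the prenyl group: the two quaternary ring carbons hold radical and alkene diaxial (fast 5-exo), attack at the unsubstituted alkene carbon excludes 6-endo closure, and slow addition of Bu3SnH under a low stationary O2 concentration leaves oxygen as the only fast partner of the longer-lived tertiary radical.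

**Compound list**

1 | (2R)-2-methylbutanoic acid | CC[C@@H](C)C(=O)O | starting material
2 | (2R)-2-methylbutanoyl chloride | CC[C@@H](C)C(=O)Cl | intermediate
3 | 2-methylbenzene-1,3,5-triol | Cc1c(O)cc(O)cc1O | starting material
4 | (2R)-2-methyl-1-(2,4,6-trihydroxy-3-methylphenyl)butan-1-one | CC[C@@H](C)C(=O)c1c(O)cc(O)c(C)c1O | intermediate
5 | 3,5-dihydroxy-2-methyl-6-methylidene-4-[(2R)-2-methylbutanoyl]cyclohexa-2,4-dien-1-one (ortho-quinone methide) | CC[C@@H](C)C(=O)C1=C(O)C(=C)C(=O)C(C)=C1O | intermediate
6 | (2R)-2-methyl-1-{2,4,6-trihydroxy-3-methyl-5-[(phenylselanyl)methyl]phenyl}butan-1-one | CC[C@@H](C)C(=O)c1c(O)c(C[Se]c2ccccc2)c(O)c(C)c1O | intermediate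
7 | (6R)-3,5-dihydroxy-6-methyl-4-[(2R)-2-methylbutanoyl]-6-(2-methylprop-1-en-1-yl)-2-[(phenylselanyl)methyl]cyclohexa-2,4-dien-1-one | CC[C@@H](C)C(=O)C1=C(O)[C@](C=C(C)C)(C)C(=O)C(C[Se]c2ccccc2)=C1O | intermediate
8 | (2R,6R)-5-hydroxy-6-methyl-4-[(2R)-2-methylbutanoyl]-2-(3-methylbut-2-en-1-yl)-6-(2-methylprop-1-en-1-yl)-2-[(phenylselanyl)methyl]cyclohex-4-ene-1,3-dione | CC[C@@H](C)C(=O)C1=C(O)[C@](C=C(C)C)(C)C(=O)[C@@](CC=C(C)C)(C[Se]c2ccccc2)C1=O | intermediate
9 | (1R,5R,6R)-6-(2-hydroperoxypropan-2-yl)-4-hydroxy-5-methyl-3-[(2R)-2-methylbutanoyl]-1-(3-methylbut-2-en-1-yl)bicyclo[3.2.1]oct-3-ene-2,8-dione | CC[C@@H](C)C(=O)C1=C(O)[C@]2(C)C(=O)[C@@](CC=C(C)C)(C[C@H]2C(C)(C)OO)C1=O | intermediate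
10 | (1R,5R,6R)-4-hydroxy-6-(2-hydroxypropan-2-yl)-5-methyl-3-[(2R)-2-methylbutanoyl]-1-(3-methylbut-2-en-1-yl)bicyclo[3.2.1]oct-3-ene-2,8-dione | CC[C@@H](C)C(=O)C1=C(O)[C@]2(C)C(=O)[C@@](CC=C(C)C)(C[C@H]2C(C)(C)O)C1=O | target

**Count and risks**

Total step count: 6. Longest linear sequence: 6 steps (1 to 10; 3 enters at step 2).

Steps most likely to fail:

Step 4 (proposed new method). What may go wrong: O- instead of C-alkenylation, reaction at the selanylmethyl-bearing ring carbon, stalling of the catalyst by O,O-chelation of the acylphenoxide or by selenium, and poor enantioface selection. Fallback with known chemistry, setting out from 6: a Tsuji–Trost asymmetric allylic dearomatization with 2-methylallyl acetate ([Pd(C3H5)Cl]2, (R,R)-DACH-phenyl ligand, Et3N) should give the 2-methylallyl dienone F1. Tsuji–Trost prenylation under the conditions of step 5 should then give the 2-methylallyl trione F2. A metal-hydride hydrogen-atom-transfer alkene isomerization (CoCl(salen) with salen = N,N'-bis(3,5-di-tert-butylsalicylidene)cyclohexane-1,2-diaminate, PhSiH3, benzene, rt) should move the double bond into the 2-methylprop-1-enyl position. Because this isomer is expected to be the minor partner at equilibrium, it would be separated on AgNO3-impregnated silica and F2 recycled. The fallback comes back to the route at 8.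

Step 5. What may go wrong: poor facial selectivity at the new quaternary carbon, O-prenylation or attack at the substituted allyl terminus, and loss of benzeneselenolate from the enolate by retro-Michael reaction. Fallback, setting out from 4, which reverses the order in which the two groups reach C1: aromatic C-prenylation (prenyl bromide, aq. KOH, 0 °C) should give the prenyl arene F3. Dearomative alkenylation as in step 4 should give the prenyl dienone F4. C-alkylation of its enol with chloromethyl phenyl selenide (K2CO3, DMF, 0 °C) then brings in the selanylmethyl group last. If the ring itself steers an incoming group onto the face of the alkenyl substituent (past the vinylic CH, not past the methyl group), that bias now gives the cis isomer. The fallback comes back to the route at 8.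

Step 6. What may go wrong: capture of the primary radical by O2 or Bu3SnH before ring closure, ring expansion by 1,2-acyl shift, and 6-exo addition of the tertiary radical to the prenyl group before it meets O2. Fallback, setting out from 8, which separates ring closure from oxygenation: a phenylselanyl group-transfer radical cyclization (Bu3SnSnBu3 (cat.), PhSeSePh (cat.), hν, benzene, rt) should give the tertiary selenide F5; premature capture of the primary radical by the diselenide only returns 8. Treating F5 with Bu3SnH and air and then PPh3, as in step 6, should replace selenium by hydroxyl through 9, with no ring closure left to compete. The fallback comes back to the route at 10.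

Further compounds
F1 | step 4 | (6R)-3,5-dihydroxy-6-methyl-4-[(2R)-2-methylbutanoyl]-6-(2-methylprop-2-en-1-yl)-2-[(phenylselanyl)methyl]cyclohexa-2,4-dien-1-one | CC[C@@H](C)C(=O)C1=C(O)[C@](CC(C)=C)(C)C(=O)C(C[Se]c2ccccc2)=C1O
F2 | step 4 | (2R,6R)-5-hydroxy-6-methyl-4-[(2R)-2-methylbutanoyl]-2-(3-methylbut-2-en-1-yl)-6-(2-methylprop-2-en-1-yl)-2-[(phenylselanyl)methyl]cyclohex-4-ene-1,3-dione | CC[C@@H](C)C(=O)C1=C(O)[C@](CC(C)=C)(C)C(=O)[C@@](CC=C(C)C)(C[Se]c2ccccc2)C1=O
F3 | step 5 | (2R)-2-methyl-1-[2,4,6-trihydroxy-3-methyl-5-(3-methylbut-2-en-1-yl)phenyl]butan-1-one | CC[C@@H](C)C(=O)c1c(O)c(CC=C(C)C)c(O)c(C)c1O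
F4 | step 5 | (6R)-3,5-dihydroxy-6-methyl-4-[(2R)-2-methylbutanoyl]-2-(3-methylbut-2-en-1-yl)-6-(2-methylprop-1-en-1-yl)cyclohexa-2,4-dien-1-one | CC[C@@H](C)C(=O)C1=C(O)[C@](C=C(C)C)(C)C(=O)C(CC=C(C)C)=C1O
F5 | step 6 | (1R,5R,6R)-4-hydroxy-5-methyl-3-[(2R)-2-methylbutanoyl]-1-(3-methylbut-2-en-1-yl)-6-[2-(phenylselanyl)propan-2-yl]bicyclo[3.2.1]oct-3-ene-2,8-dione | CC[C@@H](C)C(=O)C1=C(O)[C@]2(C)C(=O)[C@@](CC=C(C)C)(C[C@H]2C(C)(C)[Se]c3ccccc3)C1=O
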